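The carbonyl at C1 activates just one position of the 31-membered lactone ring (O, C1–C30), namely C2. The ring is therefore cut at C2–C3 after adding back a C2=C3 double bond, so that a phosphonate on C2 can olefinate an aldehyde at C3. One intramolecular Horner–Wadsworth–Emmons reaction forms this carbon–carbon bond and closes the macrocycle; hydrogenation then removes the alkene. The precursor is the diethylphosphonoacetate ester of 28-hydroxyoctacosanal (C3–C30). Its two chain ends are differentiated from the outset: C12 and C16 bromo alcohols are joined by a copper-catalysed Grignard coupling that leaves one terminus silylated and the other free.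

Key step: step 6

Assumption: the target is read as the saturated 31-membered lactone with thirty carbons (ring O, C1 carbonyl, C2–C30 methylenes), and 16-bromohexadecan-1-ol is taken as a catalogue compound (otherwise one step from hexadecane-1,16-diol with aqueous HBr in toluene).

Step 1
Reactants: 1 12-bromododecan-1-ol
Product: 2 tert-butyl[(12-bromododecyl)oxy]dimethylsilane
Conditions: TBSCl, imidazole, DMF, 0 °C to rt
Reagents that add atoms: tert-butyldimethylsilyl chloride, CC(C)(C)[Si](C)(C)Cl
Why: Imidazole-promoted silylation of a primary alcohol (Corey silyl ether protection) is fast and leaves the primary alkyl bromide untouched, so the hydroxyl is masked before the carbon–magnesium bond is made.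

Step 2
Reactants: 2 tert-butyl[(12-bromododecyl)oxy]dimethylsilane; 3 16-bromohexadecan-1-ol
Product: 6 28-[(tert-butyldimethylsilyl)oxy]octacosan-1-ol, via silyloxydodecylmagnesium bromide 4 (not isolated), via chloromagnesium 16-bromohexadecan-1-olate 5 (not isolated)
Conditions: 2, Mg, THF, 45 °C; 3, MeMgCl (1.0 equiv), THF, −20 °C; combine, Li2CuCl4 (3 mol %), THF, −20 °C to rt; aq. NH4Cl
Reagents that add atoms: none
Why: Under Li2CuCl4 catalysis (divalent copper precatalyst, Kochi-type sp3–sp3 cross-coupling) a primary alkyl Grignard reagent couples with a primary alkyl bromide faster than it attacks a silyl ether or a magnesium alkoxide, so pre-forming alkoxide 5 with MeMgCl lets the unprotected bromo alcohol be used and should give a C28 chain with one silylated and one free terminus without any statistical step.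

Step 3
Reactants: 6 28-[(tert-butyldimethylsilyl)oxy]octacosan-1-ol; 7 diethylphosphonoacetic acid
Product: 8 28-[(tert-butyldimethylsilyl)oxy]octacosyl 2-(diethoxyphosphoryl)acetate
Conditions: DCC, DMAP (cat.), CH2Cl2, 0 °C to rt
Reagents that add atoms: none
Why: Steglich esterification: DCC activates acid 7 and DMAP transfers the acyl group to the unhindered primary alcohol under neutral conditions that leave the silyl ether and the phosphonate esters intact.

Step 4
Reactants: 8 28-[(tert-butyldimethylsilyl)oxy]octacosyl 2-(diethoxyphosphoryl)acetate
Product: 9 28-hydroxyoctacosyl 2-(diethoxyphosphoryl)acetate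
Conditions: HF·pyridine, pyridine, THF, 0 °C to rt
Reagents that add atoms: none
Why: Fluoride-driven cleavage of a primary tert-butyldimethylsilyl ether by buffered HF·pyridine (silyl ether deprotection through Si–F bond formation) is compatible with carboxylic and phosphonate esters, which are not attacked by this mildly acidic, weakly nucleophilic reagent.

Step 5
Reactants: 9 28-hydroxyoctacosyl 2-(diethoxyphosphoryl)acetate
Product: 10 28-oxooctacosyl 2-(diethoxyphosphoryl)acetate
Conditions: Dess–Martin periodinane, CH2Cl2, rt; used directly in step 6
Reagents that add atoms: none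
Why: Dess–Martin oxidation converts a primary alcohol into the aldehyde at room temperature under near-neutral conditions without over-oxidation and without enolising the phosphonoacetate, a routine way to reach phosphonate aldehydes for ring closure.

Step 6
Reactants: 10 28-oxooctacosyl 2-(diethoxyphosphoryl)acetate
Product: 11 (E)-oxacyclohentriacont-3-en-2-one
Conditions: LiCl (10 equiv), DBU (5 equiv), MeCN/THF 3:1, 40 °C; 10 in THF added by syringe pump over 12 h, final concentration about 1 mM
Reagents that add atoms: none
Why: LiCl binds the phosphoryl and ester oxygens of 10, which lowers the pKa at C2 enough for DBU to generate the lithium phosphonoenolate; C2 then adds to the aldehyde carbon C3 and the beta-alkoxyphosphonate collapses through an oxaphosphetane with loss of diethyl phosphate to give the C2=C3 enoate. The closest known reaction type is the Masamune–Roush variant of the intramolecular Horner–Wadsworth–Emmons olefination as used for unsaturated macrolactones. The 31-membered ring is closed end to end by carbon–carbon bond formation, the carbanion attacking a carbonyl group that lies outside the forming ring (exo-trig), and a ring of this size carries no transannular strain. No stereocenter is created; the stabilised phosphonate should favour the E alkene, but the geometry is erased in step 7. The step needs ring closure to win over intermolecular olefination, which the slow addition secures by keeping free 10 far below millimolar, and it needs deprotonation at C2 and not at the aldehyde alpha-carbon C4, which is secured because only C2 lies between the carbonyl and the phosphoryl group and the amine base is too weak to enolise the aldehyde; THF as co-solvent keeps the waxy C28 chain in solution.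

Step 7
Reactants: 11 (E)-oxacyclohentriacont-3-en-2-one
Product: 12 oxacyclohentriacontan-2-one
Conditions: H2 (1 atm), 10% Pd/C, EtOAc, rt
Reagents that add atoms: none
Why: Heterogeneous catalytic hydrogenation over palladium metal saturates the disubstituted conjugated alkene readily, while the saturated lactone has no benzylic or allylic C–O bond and is inert.

Compound list
1 | 12-bromododecan-1-ol | OCCCCCCCCCCCCBr | starting material
2 | tert-butyl[(12-bromododecyl)oxy]dimethylsilane | CC(C)(C)[Si](C)(C)OCCCCCCCCCCCCBr | intermediate
3 | 16-bromohexadecan-1-ol | OCCCCCCCCCCCCCCCCBr | starting material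
4 | {12-[(tert-butyldimethylsilyl)oxy]dodecyl}magnesium bromide | CC(C)(C)[Si](C)(C)OCCCCCCCCCCCC[Mg]Br | intermediate
5 | chloromagnesium 16-bromohexadecan-1-olate | BrCCCCCCCCCCCCCCCCO[Mg]Cl | intermediate
6 | 28-[(tert-butyldimethylsilyl)oxy]octacosan-1-ol | CC(C)(C)[Si](C)(C)OCCCCCCCCCCCCCCCCCCCCCCCCCCCCO | intermediate
7 | diethylphosphonoacetic acid | CCOP(=O)(OCC)CC(=O)O | starting material
8 | 28-[(tert-butyldimethylsilyl)oxy]octacosyl 2-(diethoxyphosphoryl)acetate | CCOP(=O)(OCC)CC(=O)OCCCCCCCCCCCCCCCCCCCCCCCCCCCCO[Si](C)(C)C(C)(C)C | intermediate
9 | 28-hydroxyoctacosyl 2-(diethoxyphosphoryl)acetate | CCOP(=O)(OCC)CC(=O)OCCCCCCCCCCCCCCCCCCCCCCCCCCCCO | intermediate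
10 | 28-oxooctacosyl 2-(diethoxyphosphoryl)acetate | CCOP(=O)(OCC)CC(=O)OCCCCCCCCCCCCCCCCCCCCCCCCCCCC=O | intermediate
11 | (E)-oxacyclohentriacont-3-en-2-one | O=C1/C=C/CCCCCCCCCCCCCCCCCCCCCCCCCCCO1 | intermediate
12 | oxacyclohentriacontan-2-one | O=C1CCCCCCCCCCCCCCCCCCCCCCCCCCCCCO1 | target

Total step count: 7. Longest linear sequence: 7 steps (1 to 12); 3 and 7 enter as bought.

Steps most likely to fail

Step 6. Intermolecular olefination may outrun ring closure and give the cyclic dimer and linear oligomers, and the aldehyde may self-condense during the long addition. The fallback closes the ring at the ester C–O bond instead; it sets out from 6 and comes back at 12. Alcohol 6 would be treated with I2, PPh3 and imidazole to give tert-butyl[(28-iodooctacosyl)oxy]dimethylsilane F1. The lithium enolate of tert-butyl acetate (LiN(iPr)2, THF/DMPU, −78 °C to rt) would be alkylated with F1 to give tert-butyl 30-[(tert-butyldimethylsilyl)oxy]triacontanoate F2. Aqueous trifluoroacetic acid in CH2Cl2, followed by a brief K2CO3/MeOH wash and acidification, would remove both the tert-butyl ester and the silyl ether to give 30-hydroxytriacontanoic acid F3. Yamaguchi lactonisation (2,4,6-trichlorobenzoyl chloride, Et3N, THF, then slow addition to DMAP in refluxing toluene) would then close the ring to 12 directly.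

Step 2. Wurtz-type homocoupling during Grignard formation, or a sluggish catalytic coupling of the poorly soluble magnesium alkoxide, may leave unreacted bromide. The fallback replaces the catalytic coupling by a stoichiometric sulfone alkylation; it sets out from 2 (with 3) and comes back at 6. Bromide 2 would be heated with PhSO2Na in DMF to give tert-butyldimethyl{[12-(phenylsulfonyl)dodecyl]oxy}silane F4. Its alpha-lithio derivative (n-BuLi, THF, −78 °C) would be alkylated in THF/DMPU with the lithium alkoxide of 3 (from 3 and one equivalent of n-BuLi) to give racemic 28-[(tert-butyldimethylsilyl)oxy]-17-(phenylsulfonyl)octacosan-1-ol F5. Reductive desulfonylation with Na/Hg amalgam and Na2HPO4 in MeOH/THF would give 6.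

Step 5. The phosphonate-bearing aldehyde may condense with itself or over-oxidise during oxidation, work-up or storage. The fallback carries the aldehyde as an acetal and releases it by hydrolysis; it sets out from 6 and comes back at 10. Alcohol 6 would be oxidised with Dess–Martin periodinane to 28-[(tert-butyldimethylsilyl)oxy]octacosanal F6. HC(OMe)3 and catalytic p-TsOH in MeOH would form the dimethyl acetal and cleave the silyl ether in the same flask, giving 28,28-dimethoxyoctacosan-1-ol F7. DCC/DMAP esterification with 7 would give 28,28-dimethoxyoctacosyl 2-(diethoxyphosphoryl)acetate F8. Brief hydrolysis with aqueous trifluoroacetic acid in CH2Cl2 at 0 °C would release 10 immediately before cyclisation.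

Further compounds
F1 | step 6 | tert-butyl[(28-iodooctacosyl)oxy]dimethylsilane | CC(C)(C)[Si](C)(C)OCCCCCCCCCCCCCCCCCCCCCCCCCCCCI
F2 | step 6 | tert-butyl 30-[(tert-butyldimethylsilyl)oxy]triacontanoate | CC(C)(C)OC(=O)CCCCCCCCCCCCCCCCCCCCCCCCCCCCCO[Si](C)(C)C(C)(C)C
F3 | step 6 | 30-hydroxytriacontanoic acid | OC(=O)CCCCCCCCCCCCCCCCCCCCCCCCCCCCCO
F4 | step 2 | tert-butyldimethyl{[12-(phenylsulfonyl)dodecyl]oxy}silane | CC(C)(C)[Si](C)(C)OCCCCCCCCCCCCS(=O)(=O)c1ccccc1
F5 | step 2 | 28-[(tert-butyldimethylsilyl)oxy]-17-(phenylsulfonyl)octacosan-1-ol (racemic) | CC(C)(C)[Si](C)(C)OCCCCCCCCCCCC(S(=O)(=O)c1ccccc1)CCCCCCCCCCCCCCCCO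
F6 | step 5 | 28-[(tert-butyldimethylsilyl)oxy]octacosanal | CC(C)(C)[Si](C)(C)OCCCCCCCCCCCCCCCCCCCCCCCCCCCC=O
F7 | step 5 | 28,28-dimethoxyoctacosan-1-ol | COC(OC)CCCCCCCCCCCCCCCCCCCCCCCCCCCO
F8 | step 5 | 28,28-dimethoxyoctacosyl 2-(diethoxyphosphoryl)acetate | CCOP(=O)(OCC)CC(=O)OCCCCCCCCCCCCCCCCCCCCCCCCCCCC(OC)OC
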